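The route rests on reading the E-C2=C3(Me) olefin of the 14-membered carbocycle (C1–C14), which adjoins the C1 carbinol, as a C2≡C3 alkyne. Ring-closing alkyne metathesis of an acyclic bis(methyl-capped) diyne forges that triple bond and the macrocycle in one operation and leaves both Z olefins untouched. The propargylic C1 hydroxyl then directs trans-hydroalumination–iodination, guides epoxidation to the homoallylic C12=C13 olefin while C3 carries iodine, and the iodide is finally replaced by methyl. The metathesis precursor is a (1R,6R)-8Z,12Z-dienediyne bearing a C1 triethylsilyl ether and a tertiary tert-butyldimethylsilyl ether, built from (R)-α-terpineol.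

Key step: step 11

Atom labels: the carbinol carbon that carries the acetate is C1; the ring then runs through the C2=C3 olefin (methyl on C3), C4, C5, C6 (which carries the 2-hydroxypropan-2-yl group), C7, the C8=C9 olefin (methyl on C9), C10, C11, the C12–C13 epoxide (methyl on C13) and C14 back to C1. Acyclic intermediates keep these labels.

The bishydroxamic acid ligand of step 14 is used as the enantiomer that delivers oxygen to the C12=C13 face giving the (12S,13R)-epoxide; that enantiomer is chosen by trial.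

Step 1
Reactants: 1 (R)-(+)-α-terpineol
Product: 2 (R)-α-terpinyl tert-butyldimethylsilyl ether
Conditions: tBuMe2SiOTf, 2,6-lutidine, CH2Cl2, 0 °C → rt
Reagents that add atoms: tert-butyldimethylsilyl triflate (CC(C)(C)[Si](C)(C)OS(=O)(=O)C(F)(F)F)
Why: Silylation of the tertiary alcohol with the silyl triflate under lutidine buffering should avoid acid-induced rearrangement of the terpene and masks the hydroxyl that would otherwise form a lactol with the aldehyde released in step 2; the C6 stereocentre is taken unchanged from the chiral pool.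

Step 2
Reactants: 2 (R)-α-terpinyl tert-butyldimethylsilyl ether
Product: 5 (5R)-5-[2-(tert-butyldimethylsilyloxy)propan-2-yl]-7,7-dimethoxyheptan-2-one, via hydroperoxy aldehyde 3 (not isolated), via hydroperoxy acetal 4 (not isolated)
Conditions: O3, CH2Cl2/MeOH, −78 °C; TsOH·H2O (cat.), rt; NaHCO3, then Me2S, rt
Reagents that add atoms: ozone ([O-][O+]=O); methanol (CO)
Why: Ozonolysis with a terminus-differentiating work-up should work because the trisubstituted olefin fragments to the ketone oxide, which methanol traps, and a free aldehyde, which alone is acetalised before the hydroperoxide is reduced to the methyl ketone.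

Step 3
Reactants: 5 (5R)-5-[2-(tert-butyldimethylsilyloxy)propan-2-yl]-7,7-dimethoxyheptan-2-one
Product: 8 tert-butyl{[2-((3R)-1,1-dimethoxyoct-6-yn-3-yl)propan-2-yl]oxy}dimethylsilane, via enol phosphate 6 (not isolated), via lithium acetylide 7 (not isolated)
Conditions: LiN(iPr)2, THF, −78 °C; ClP(O)(OEt)2; LiN(iPr)2 (2.3 equiv), −78 °C → rt; MeI, DMPU, 0 °C → rt
Reagents that add atoms: iodomethane (CI)
Why: Kinetic enolisation at the methyl group, phosphorylation and double dehydro-elimination (methyl ketone to terminal alkyne via the enol phosphate) should give the lithium acetylide, which is C-methylated in the same flask; the acetal and silyl ether are inert to the amide base.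

Step 4
Reactants: 8 tert-butyl{[2-((3R)-1,1-dimethoxyoct-6-yn-3-yl)propan-2-yl]oxy}dimethylsilane
Product: 9 (3R)-3-[2-(tert-butyldimethylsilyloxy)propan-2-yl]oct-6-ynal
Conditions: AcOH/THF/H2O (3:1:1), rt
Reagents that add atoms: water (O)
Why: Mild aqueous acid hydrolyses the dimethyl acetal (acetal hydrolysis) while the hindered tertiary silyl ether and the internal alkyne should be untouched.

Step 5
Reactants: 9 (3R)-3-[2-(tert-butyldimethylsilyloxy)propan-2-yl]oct-6-ynal
Product: 10 tert-butyl{[2-((2Z,5R)-2-iododec-2-en-8-yn-5-yl)propan-2-yl]oxy}dimethylsilane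
Conditions: [Ph3PEt]I, nBuLi, THF, rt; I2, −78 °C; NaN(SiMe3)2, −78 → −20 °C; then 9, −78 °C → rt
Reagents that add atoms: ethyltriphenylphosphonium iodide (CC[P+](c1ccccc1)(c1ccccc1)c1ccccc1.[I-]); iodine (II)
Why: The Stork–Zhao olefination in its α-iodoethylidene form (a Wittig reaction) is known to turn aliphatic aldehydes into (Z)-2-iodo-2-alkenes, which places iodine cis to C7 so that the later coupling gives the Z-C8=C9 olefin.

Step 6
Reactants: 11 allyl alcohol
Product: 12 allyl N,N-diisopropylcarbamate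
Conditions: iPr2NC(O)Cl, Et3N, CH2Cl2, reflux
Reagents that add atoms: N,N-diisopropylcarbamoyl chloride (CC(C)N(C(C)C)C(Cl)=O)
Why: O-Carbamoylation of a primary alcohol is routine and installs the directing group needed for the lithiation of step 9.

Step 7
Reactants: 12 allyl N,N-diisopropylcarbamate; 10 tert-butyl{[2-((2Z,5R)-2-iododec-2-en-8-yn-5-yl)propan-2-yl]oxy}dimethylsilane
Product: 14 (4Z,7R)-7-[2-(tert-butyldimethylsilyloxy)propan-2-yl]-4-methyldodec-4-en-10-yn-1-yl N,N-diisopropylcarbamate, via alkylborane 13 (not isolated)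
Conditions: 12, 9-BBN, THF, rt; then 10, Pd(dppf)Cl2 (5 mol%), AsPh3, Cs2CO3, DMF/H2O, rt
Reagents that add atoms: none
Why: Anti-Markovnikov hydroboration of the terminal olefin (complete before the alkyne-containing iodide is added) and B-alkyl Suzuki–Miyaura coupling with retention at the alkenyl iodide should transfer the Z geometry to C8=C9 and deliver C10–C12 with the carbamate already in place.

Step 8
Reactants: 15 but-2-yn-1-ol
Product: 16 but-2-ynal
Conditions: MnO2, CH2Cl2, rt; filtered and used as a titrated solution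
Reagents that add atoms: none
Why: Activated MnO2 oxidises propargylic alcohols to ynals without over-oxidation (propargylic alcohol oxidation), and the volatile aldehyde is kept in solution.

Step 9
Reactants: 14 (4Z,7R)-7-[2-(tert-butyldimethylsilyloxy)propan-2-yl]-4-methyldodec-4-en-10-yn-1-yl N,N-diisopropylcarbamate; 16 but-2-ynal; 17 isopropenylboronic acid pinacol ester
Product: 21 (4R,6Z,10Z,13R)-13-[2-(tert-butyldimethylsilyloxy)propan-2-yl]-6,10-dimethyloctadeca-6,10-diene-2,16-diyn-4-ol, via lithiated carbamate 18 (not isolated), via boronate complex 19 (not isolated), via allylboronate 20 (not isolated)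
Conditions: sBuLi, (−)-sparteine, Et2O, −78 °C; 17, −78 °C; MgBr2·OEt2, −78 °C → reflux; then 16, 0 °C → rt; aqueous work-up
Reagents that add atoms: none
Why: Sparteine-mediated deprotonation of the carbamate (Hoppe lithiation) removes the pro-S hydrogen at C12, borylation with retention and 1,2-metalate rearrangement with inversion (lithiation–borylation) should give the (R)-α-substituted methallyl boronate, and its allylboration of the ynal through a chair whose α-chain is forced axial by the 2-methyl group transfers chirality to set C1 as R and C12=C13 as Z.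

Step 10
Reactants: 21 (4R,6Z,10Z,13R)-13-[2-(tert-butyldimethylsilyloxy)propan-2-yl]-6,10-dimethyloctadeca-6,10-diene-2,16-diyn-4-ol
Product: 22 (4R,6Z,10Z,13R)-13-[2-(tert-butyldimethylsilyloxy)propan-2-yl]-6,10-dimethyl-4-(triethylsilyloxy)octadeca-6,10-diene-2,16-diyne
Conditions: Et3SiCl, imidazole, DMAP (cat.), CH2Cl2, 0 °C → rt
Reagents that add atoms: chlorotriethylsilane (CC[Si](Cl)(CC)CC)
Why: Standard silylation of the secondary propargylic alcohol removes the protic group that would deactivate the alkylidyne catalyst and gives an ether that can later be cleaved beside the tertiary silyl ether.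

Step 11
Reactants: 22 (4R,6Z,10Z,13R)-13-[2-(tert-butyldimethylsilyloxy)propan-2-yl]-6,10-dimethyl-4-(triethylsilyloxy)octadeca-6,10-diene-2,16-diyne
Product: 23 (1R,6R,8Z,12Z)-6-[2-(tert-butyldimethylsilyloxy)propan-2-yl]-9,13-dimethyl-1-(triethylsilyloxy)cyclotetradeca-8,12-dien-2-yne
Conditions: Mo(≡CC6H4OMe-4)(OSiPh3)3 (10 mol%), powdered 5 Å molecular sieves, toluene (0.002 M), rt → 60 °C
Reagents that add atoms: none
Why: The molybdenum alkylidyne adds [2+2] to one methyl-capped alkyne to give a metallacyclobutadiene, cycloreverts with loss of 2-butyne (taken up by the sieves), and the substrate-bound alkylidyne then engages the second alkyne intramolecularly, so the C2≡C3 bond and the ring form in one catalytic cycle. This is ring-closing alkyne metathesis with a molybdenum alkylidyne triarylsilanolate, a reaction class well established for 12- to 20-membered cycloalkynes that carry propargylic silyl ethers. The carbocycle C1–C14 closes by joining the two chain termini at C2 and C3, with both alkyne carbons becoming ring members (an endo-type macrocyclisation), and a 14-membered ring holds the linear C1–C2≡C3–C4 unit without strain. No stereocentre is created: C1 and C6 pass through unchanged, and the Z olefins cannot isomerise because the alkylidyne does not react with alkenes. The step needs alkyne-over-alkene chemoselectivity, which is inherent to the catalyst, and ring closure over oligomerisation, which high dilution, removal of 2-butyne and the chain-bending Z-C8=C9 and Z-C12=C13 olefins should secure; the two silyl ethers keep protic groups away from the metal.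

Step 12
Reactants: 23 (1R,6R,8Z,12Z)-6-[2-(tert-butyldimethylsilyloxy)propan-2-yl]-9,13-dimethyl-1-(triethylsilyloxy)cyclotetradeca-8,12-dien-2-yne
Product: 24 (1R,6R,8Z,12Z)-6-[2-(tert-butyldimethylsilyloxy)propan-2-yl]-9,13-dimethylcyclotetradeca-8,12-dien-2-yn-1-ol
Conditions: PPTS, MeOH/CH2Cl2, 0 °C → rt
Reagents that add atoms: none
Why: Acid-catalysed methanolysis cleaves the secondary triethylsilyl ether far faster than the hindered tertiary tert-butyldimethylsilyl ether (selective desilylation) and frees the C1 hydroxyl as a directing group.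

Step 13
Reactants: 24 (1R,6R,8Z,12Z)-6-[2-(tert-butyldimethylsilyloxy)propan-2-yl]-9,13-dimethylcyclotetradeca-8,12-dien-2-yn-1-ol
Product: 26 (1R,2Z,6R,8Z,12Z)-6-[2-(tert-butyldimethylsilyloxy)propan-2-yl]-3-iodo-9,13-dimethylcyclotetradeca-2,8,12-trien-1-ol, via alkenylalanate 25 (not isolated)
Conditions: NaAlH2(OCH2CH2OMe)2, THF, 0 °C → rt; EtOAc; then I2, THF, −78 → 0 °C
Reagents that add atoms: iodine (II)
Why: The C1 alkoxide delivers hydride to C2 and holds aluminium on C3 in a five-membered chelate (alkoxide-directed trans-hydroalumination of a propargylic alcohol), and iodinolysis with retention should give the C3 iodide with C1 and C4 trans.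

Step 14
Reactants: 26 (1R,2Z,6R,8Z,12Z)-6-[2-(tert-butyldimethylsilyloxy)propan-2-yl]-3-iodo-9,13-dimethylcyclotetradeca-2,8,12-trien-1-ol
Product: 27 (1R,2Z,6R,8Z,12S,13R)-6-[2-(tert-butyldimethylsilyloxy)propan-2-yl]-12,13-epoxy-3-iodo-9,13-dimethylcyclotetradeca-2,8-dien-1-ol
Conditions: VO(OiPr)3 (5 mol%), trans-N,N′-dihydroxy-N,N′-bis(diphenylacetyl)cyclohexane-1,2-diamine (10 mol%, enantiomer giving the (12S,13R)-epoxide), cumene hydroperoxide, toluene, rt
Reagents that add atoms: cumene hydroperoxide (CC(C)(OO)c1ccccc1)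
Why: In this vanadium-catalysed hydroxyl-directed epoxidation with a chiral bishydroxamic acid ligand the C1 vanadate should deliver the peroxide oxygen only to the homoallylic, electron-rich C12=C13 olefin (the allylic C2=C3 bears iodine and is deactivated, C8=C9 is out of reach, and the tertiary hydroxyl is silylated), with the ligand fixing the face that gives the (12S,13R)-epoxide.

Step 15
Reactants: 27 (1R,2Z,6R,8Z,12S,13R)-6-[2-(tert-butyldimethylsilyloxy)propan-2-yl]-12,13-epoxy-3-iodo-9,13-dimethylcyclotetradeca-2,8-dien-1-ol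
Product: 28 (1R,2E,6R,8Z,12S,13R)-6-[2-(tert-butyldimethylsilyloxy)propan-2-yl]-12,13-epoxy-3,9,13-trimethylcyclotetradeca-2,8-dien-1-ol
Conditions: Me2Zn, Pd(dppf)Cl2 (10 mol%), THF, 0 → 45 °C
Reagents that add atoms: dimethylzinc (C[Zn]C)
Why: Negishi methylation of the alkenyl iodide proceeds with retention and tolerates the zinc alkoxide and the epoxide, so the E-C2=C3(Me) olefin should result; it is run before acetylation because an allylic acetate would ionise with zerovalent palladium.

Step 16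
Reactants: 28 (1R,2E,6R,8Z,12S,13R)-6-[2-(tert-butyldimethylsilyloxy)propan-2-yl]-12,13-epoxy-3,9,13-trimethylcyclotetradeca-2,8-dien-1-ol
Product: 29 (1R,2E,6R,8Z,12S,13R)-12,13-epoxy-6-(2-hydroxypropan-2-yl)-3,9,13-trimethylcyclotetradeca-2,8-dien-1-ol
Conditions: Bu4NF, THF, 0 → 45 °C
Reagents that add atoms: none
Why: Fluoride-mediated desilylation removes the tertiary silyl ether at a stage where no ester is present that it could cleave, and the epoxide and allylic alcohol should be stable to it.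

Step 17
Reactants: 29 (1R,2E,6R,8Z,12S,13R)-12,13-epoxy-6-(2-hydroxypropan-2-yl)-3,9,13-trimethylcyclotetradeca-2,8-dien-1-ol
Product: 30 (1R,2E,6R,8Z,12S,13R)-12,13-epoxy-6-(2-hydroxypropan-2-yl)-3,9,13-trimethylcyclotetradeca-2,8-dien-1-yl acetate (CNP0254503.2)
Conditions: Ac2O (1.3 equiv), pyridine, DMAP (cat.), CH2Cl2, 0 °C
Reagents that add atoms: acetic anhydride (CC(=O)OC(C)=O)
Why: Acylation discriminates cleanly between the secondary allylic C1 hydroxyl and the hindered tertiary hydroxyl (chemoselective acetylation), which should give the target without touching a stereocentre.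

Compound list

1 | (R)-(+)-α-terpineol, (R)-2-(4-methylcyclohex-3-en-1-yl)propan-2-ol | CC1=CC[C@@H](CC1)C(C)(C)O | starting material
2 | (R)-α-terpinyl tert-butyldimethylsilyl ether, tert-butyldimethyl{[2-((1R)-4-methylcyclohex-3-en-1-yl)propan-2-yl]oxy}silane | CC1=CC[C@@H](CC1)C(C)(C)O[Si](C)(C)C(C)(C)C | intermediate
3 | (3R)-3-[2-(tert-butyldimethylsilyloxy)propan-2-yl]-6-hydroperoxy-6-methoxyheptanal (both C6 epimers) | CC(OC)(OO)CC[C@@H](C(C)(C)O[Si](C)(C)C(C)(C)C)CC=O | intermediate
4 | tert-butyl{[2-((3R)-6-hydroperoxy-1,1,6-trimethoxyheptan-3-yl)propan-2-yl]oxy}dimethylsilane (both C6 epimers) | CC(OC)(OO)CC[C@@H](C(C)(C)O[Si](C)(C)C(C)(C)C)CC(OC)OC | intermediate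
5 | (5R)-5-[2-(tert-butyldimethylsilyloxy)propan-2-yl]-7,7-dimethoxyheptan-2-one | CC(=O)CC[C@@H](C(C)(C)O[Si](C)(C)C(C)(C)C)CC(OC)OC | intermediate
6 | diethyl (5R)-5-[2-(tert-butyldimethylsilyloxy)propan-2-yl]-7,7-dimethoxyhept-1-en-2-yl phosphate | C=C(OP(=O)(OCC)OCC)CC[C@@H](C(C)(C)O[Si](C)(C)C(C)(C)C)CC(OC)OC | intermediate
7 | lithium acetylide of (5R)-5-[2-(tert-butyldimethylsilyloxy)propan-2-yl]-7,7-dimethoxyhept-1-yne | [Li]C#CCC[C@@H](C(C)(C)O[Si](C)(C)C(C)(C)C)CC(OC)OC | intermediate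
8 | tert-butyl{[2-((3R)-1,1-dimethoxyoct-6-yn-3-yl)propan-2-yl]oxy}dimethylsilane | CC#CCC[C@@H](C(C)(C)O[Si](C)(C)C(C)(C)C)CC(OC)OC | intermediate
9 | (3R)-3-[2-(tert-butyldimethylsilyloxy)propan-2-yl]oct-6-ynal | CC#CCC[C@@H](C(C)(C)O[Si](C)(C)C(C)(C)C)CC=O | intermediate
10 | tert-butyl{[2-((2Z,5R)-2-iododec-2-en-8-yn-5-yl)propan-2-yl]oxy}dimethylsilane (iodine on C9, cis to C7) | CC#CCC[C@@H](C(C)(C)O[Si](C)(C)C(C)(C)C)C/C=C(/C)I | intermediate
11 | allyl alcohol (prop-2-en-1-ol) | C=CCO | starting material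
12 | allyl N,N-diisopropylcarbamate | C=CCOC(=O)N(C(C)C)C(C)C | intermediate
13 | 3-(9-borabicyclo[3.3.1]nonan-9-yl)propyl N,N-diisopropylcarbamate | CC(C)N(C(C)C)C(=O)OCCCB1C2CCCC1CCC2 | intermediate
14 | (4Z,7R)-7-[2-(tert-butyldimethylsilyloxy)propan-2-yl]-4-methyldodec-4-en-10-yn-1-yl N,N-diisopropylcarbamate | CC#CCC[C@@H](C(C)(C)O[Si](C)(C)C(C)(C)C)C/C=C(/C)CCCOC(=O)N(C(C)C)C(C)C | intermediate
15 | but-2-yn-1-ol | CC#CCO | starting material
16 | but-2-ynal | CC#CC=O | intermediate
17 | isopropenylboronic acid pinacol ester | CC(=C)B1OC(C)(C)C(C)(C)O1 | starting material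
18 | (1S)-1-lithio derivative of 14 (lithium on C12, (−)-sparteine-bound) | CC#CCC[C@@H](C(C)(C)O[Si](C)(C)C(C)(C)C)C/C=C(/C)CC[C@H]([Li])OC(=O)N(C(C)C)C(C)C | intermediate
19 | lithium boronate complex: tetracoordinate boron carrying pinacolate, isopropenyl and the (S)-configured C12, which still bears the carbamate | CC#CCC[C@@H](C(C)(C)O[Si](C)(C)C(C)(C)C)C/C=C(/C)CC[C@H]([B-]1(C(C)=C)OC(C)(C)C(C)(C)O1)OC(=O)N(C(C)C)C(C)C.[Li+] | intermediate
20 | 2-[(3R,6Z,9R)-9-[2-(tert-butyldimethylsilyloxy)propan-2-yl]-2,6-dimethyltetradeca-1,6-dien-12-yn-3-yl]-4,4,5,5-tetramethyl-1,3,2-dioxaborolane | CC#CCC[C@@H](C(C)(C)O[Si](C)(C)C(C)(C)C)C/C=C(/C)CC[C@@H](B1OC(C)(C)C(C)(C)O1)C(C)=C | intermediate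
21 | (4R,6Z,10Z,13R)-13-[2-(tert-butyldimethylsilyloxy)propan-2-yl]-6,10-dimethyloctadeca-6,10-diene-2,16-diyn-4-ol | CC#CCC[C@@H](C(C)(C)O[Si](C)(C)C(C)(C)C)C/C=C(/C)CC/C=C(/C)C[C@@H](O)C#CC | intermediate
22 | (4R,6Z,10Z,13R)-13-[2-(tert-butyldimethylsilyloxy)propan-2-yl]-6,10-dimethyl-4-(triethylsilyloxy)octadeca-6,10-diene-2,16-diyne (ring labels 1R,6R,8Z,12Z) | CC#CCC[C@@H](C(C)(C)O[Si](C)(C)C(C)(C)C)C/C=C(/C)CC/C=C(/C)C[C@@H](O[Si](CC)(CC)CC)C#CC | intermediate
23 | (1R,6R,8Z,12Z)-6-[2-(tert-butyldimethylsilyloxy)propan-2-yl]-9,13-dimethyl-1-(triethylsilyloxy)cyclotetradeca-8,12-dien-2-yne | CC[Si](CC)(CC)O[C@H]1C#CCC[C@@H](C(C)(C)O[Si](C)(C)C(C)(C)C)C/C=C(/C)CC/C=C(/C)C1 | intermediate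
24 | (1R,6R,8Z,12Z)-6-[2-(tert-butyldimethylsilyloxy)propan-2-yl]-9,13-dimethylcyclotetradeca-8,12-dien-2-yn-1-ol | O[C@H]1C#CCC[C@@H](C(C)(C)O[Si](C)(C)C(C)(C)C)C/C=C(/C)CC/C=C(/C)C1 | intermediate
25 | sodium alkenylalanate: five-membered O–Al–C3=C2–C1 chelate of the macrocycle, aluminium also bearing two 2-methoxyethoxy groups | [Na+].COCCO[Al-]1(OCCOC)O[C@H]2/C=C1/CC[C@@H](C(C)(C)O[Si](C)(C)C(C)(C)C)C/C=C(/C)CC/C=C(/C)C2 | intermediate
26 | (1R,2Z,6R,8Z,12Z)-6-[2-(tert-butyldimethylsilyloxy)propan-2-yl]-3-iodo-9,13-dimethylcyclotetradeca-2,8,12-trien-1-ol | O[C@H]1/C=C(\I)CC[C@@H](C(C)(C)O[Si](C)(C)C(C)(C)C)C/C=C(/C)CC/C=C(/C)C1 | intermediate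
27 | (1R,2Z,6R,8Z,12S,13R)-6-[2-(tert-butyldimethylsilyloxy)propan-2-yl]-12,13-epoxy-3-iodo-9,13-dimethylcyclotetradeca-2,8-dien-1-ol | O[C@H]1/C=C(\I)CC[C@@H](C(C)(C)O[Si](C)(C)C(C)(C)C)C/C=C(/C)CC[C@@H]2O[C@]2(C)C1 | intermediate
28 | (1R,2E,6R,8Z,12S,13R)-6-[2-(tert-butyldimethylsilyloxy)propan-2-yl]-12,13-epoxy-3,9,13-trimethylcyclotetradeca-2,8-dien-1-ol | O[C@H]1/C=C(\C)CC[C@@H](C(C)(C)O[Si](C)(C)C(C)(C)C)C/C=C(/C)CC[C@@H]2O[C@]2(C)C1 | intermediate
29 | (1R,2E,6R,8Z,12S,13R)-12,13-epoxy-6-(2-hydroxypropan-2-yl)-3,9,13-trimethylcyclotetradeca-2,8-dien-1-ol | O[C@H]1/C=C(\C)CC[C@@H](C(C)(C)O)C/C=C(/C)CC[C@@H]2O[C@]2(C)C1 | intermediate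
30 | (1R,2E,6R,8Z,12S,13R)-12,13-epoxy-6-(2-hydroxypropan-2-yl)-3,9,13-trimethylcyclotetradeca-2,8-dien-1-yl acetate (CNP0254503.2) | CC(=O)O[C@H]1/C=C(\C)CC[C@@H](C(C)(C)O)C/C=C(/C)CC[C@@H]2O[C@]2(C)C1 | target

Total step count: 17. Longest linear sequence: 15 steps from 1 (steps 1–5, 7 and 9–17); steps 6 and 8 are one-step side branches.

Steps most likely to fail

Step 11. Chain-growth oligomerisation through the unhindered C3 alkyne may outpace ring closure at the hindered propargylic alkyne, or the catalyst may stall at that alkyne. The fallback closes the ring at C3–C4 by intramolecular alkylation of a terminal acetylide, without metathesis; it sets out from 2 and comes back at 23. Ozonolysis of 2 in CH2Cl2/MeOH followed by Ac2O/Et3N/DMAP (Criegee rearrangement of the methoxy hydroperoxide) would give the acetoxy aldehyde F1, in which the former ketone carbon and its methyl have become the acetyl group on the C4 oxygen. The olefination of step 5 would give the Z-iodide F2, and the coupling of step 7 with 13 the carbamate acetate F3. K2CO3/MeOH would free the hydroxy carbamate F4. Lithiation–borylation as in step 9 (one extra equivalent of sBuLi for the alkoxide, then 17) and allylboration of 3-(trimethylsilyl)propynal would give the silylalkyne diol F5. K2CO3/MeOH would give the terminal alkyne diol F6; I2/PPh3/imidazole at 0 °C the primary iodide F7; and Et3SiCl/imidazole the silyl ether F8. LiN(SiMe3)2 in THF/HMPA at high dilution would then join the acetylide carbon to C4 and give 23.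

Step 14. The conformational bias of the macrocycle may override the ligand, so that the vanadate delivers oxygen to the wrong face of C12=C13. The fallback uses that bias on the C1 epimer and corrects C1 afterwards; it sets out from 26 and comes back at 30. Mitsunobu reaction of 26 with 4-nitrobenzoic acid (PPh3, DIAD) would give the inverted ester F9, and K2CO3/MeOH the (1S)-alcohol F10. By mirror-image reasoning its directed epoxidation (VO(OiPr)3, the matching ligand enantiomer, cumene hydroperoxide) should give the (12S,13R)-epoxide F11. Me2Zn/Pd(dppf)Cl2 would give the methylated alcohol F12 and Bu4NF the (1S)-diol F13. A final Mitsunobu reaction with acetic acid would install the acetate with inversion at C1 and give 30.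

Step 9. Configurational leakage at the lithiated carbon, or incomplete chirality transfer in the allylboration, would contaminate 21 with its C1 epimer. The fallback sets C1 by catalyst-controlled ketone reduction; it sets out from 14 and comes back at 21. Lithiation of 14 with sBuLi/TMEDA (no chiral diamine), borylation with 17 and allylboration of 16 as before would give the C1-epimeric alcohols F14, still with the Z olefin. Dess–Martin periodinane (NaHCO3, CH2Cl2) would give the ynone F15. Noyori transfer hydrogenation with RuCl[(R,R)-TsDPEN](p-cymene) in propan-2-ol, which is reliable for alkynyl ketones, should return (4R)-configured 21.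

Further compounds

F1 | step 11 | (3R)-3-[2-(tert-butyldimethylsilyloxy)propan-2-yl]-5-oxopentyl acetate | CC(=O)OCC[C@@H](C(C)(C)O[Si](C)(C)C(C)(C)C)CC=O
F2 | step 11 | (3S,5Z)-3-[2-(tert-butyldimethylsilyloxy)propan-2-yl]-6-iodohept-5-en-1-yl acetate | CC(=O)OCC[C@@H](C(C)(C)O[Si](C)(C)C(C)(C)C)C/C=C(/C)I
F3 | step 11 | (3S,5Z)-3-[2-(tert-butyldimethylsilyloxy)propan-2-yl]-9-(diisopropylcarbamoyloxy)-6-methylnon-5-en-1-yl acetate | CC(=O)OCC[C@@H](C(C)(C)O[Si](C)(C)C(C)(C)C)C/C=C(/C)CCCOC(=O)N(C(C)C)C(C)C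
F4 | step 11 | (4Z,7S)-7-[2-(tert-butyldimethylsilyloxy)propan-2-yl]-9-hydroxy-4-methylnon-4-en-1-yl N,N-diisopropylcarbamate | OCC[C@@H](C(C)(C)O[Si](C)(C)C(C)(C)C)C/C=C(/C)CCCOC(=O)N(C(C)C)C(C)C
F5 | step 11 | (3R,5Z,9Z,12S)-12-[2-(tert-butyldimethylsilyloxy)propan-2-yl]-5,9-dimethyl-1-(trimethylsilyl)tetradeca-5,9-dien-1-yne-3,14-diol | OCC[C@@H](C(C)(C)O[Si](C)(C)C(C)(C)C)C/C=C(/C)CC/C=C(/C)C[C@@H](O)C#C[Si](C)(C)C
F6 | step 11 | (3R,5Z,9Z,12S)-12-[2-(tert-butyldimethylsilyloxy)propan-2-yl]-5,9-dimethyltetradeca-5,9-dien-1-yne-3,14-diol | OCC[C@@H](C(C)(C)O[Si](C)(C)C(C)(C)C)C/C=C(/C)CC/C=C(/C)C[C@@H](O)C#C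
F7 | step 11 | (3R,5Z,9Z,12S)-12-[2-(tert-butyldimethylsilyloxy)propan-2-yl]-14-iodo-5,9-dimethyltetradeca-5,9-dien-1-yn-3-ol | ICC[C@@H](C(C)(C)O[Si](C)(C)C(C)(C)C)C/C=C(/C)CC/C=C(/C)C[C@@H](O)C#C
F8 | step 11 | (3R,5Z,9Z,12S)-12-[2-(tert-butyldimethylsilyloxy)propan-2-yl]-14-iodo-5,9-dimethyl-3-(triethylsilyloxy)tetradeca-5,9-dien-1-yne | ICC[C@@H](C(C)(C)O[Si](C)(C)C(C)(C)C)C/C=C(/C)CC/C=C(/C)C[C@@H](O[Si](CC)(CC)CC)C#C
F9 | step 14 | (1S,2Z,6R,8Z,12Z)-6-[2-(tert-butyldimethylsilyloxy)propan-2-yl]-3-iodo-9,13-dimethylcyclotetradeca-2,8,12-trien-1-yl 4-nitrobenzoate | O=C(O[C@@H]1/C=C(\I)CC[C@@H](C(C)(C)O[Si](C)(C)C(C)(C)C)C/C=C(/C)CC/C=C(/C)C1)c1ccc(cc1)[N+](=O)[O-]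
F10 | step 14 | (1S,2Z,6R,8Z,12Z)-6-[2-(tert-butyldimethylsilyloxy)propan-2-yl]-3-iodo-9,13-dimethylcyclotetradeca-2,8,12-trien-1-ol | O[C@@H]1/C=C(\I)CC[C@@H](C(C)(C)O[Si](C)(C)C(C)(C)C)C/C=C(/C)CC/C=C(/C)C1
F11 | step 14 | (1S,2Z,6R,8Z,12S,13R)-6-[2-(tert-butyldimethylsilyloxy)propan-2-yl]-12,13-epoxy-3-iodo-9,13-dimethylcyclotetradeca-2,8-dien-1-ol | O[C@@H]1/C=C(\I)CC[C@@H](C(C)(C)O[Si](C)(C)C(C)(C)C)C/C=C(/C)CC[C@@H]2O[C@]2(C)C1
F12 | step 14 | (1S,2E,6R,8Z,12S,13R)-6-[2-(tert-butyldimethylsilyloxy)propan-2-yl]-12,13-epoxy-3,9,13-trimethylcyclotetradeca-2,8-dien-1-ol | O[C@@H]1/C=C(\C)CC[C@@H](C(C)(C)O[Si](C)(C)C(C)(C)C)C/C=C(/C)CC[C@@H]2O[C@]2(C)C1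
F13 | step 14 | (1S,2E,6R,8Z,12S,13R)-12,13-epoxy-6-(2-hydroxypropan-2-yl)-3,9,13-trimethylcyclotetradeca-2,8-dien-1-ol | O[C@@H]1/C=C(\C)CC[C@@H](C(C)(C)O)C/C=C(/C)CC[C@@H]2O[C@]2(C)C1
F14 | step 9 | (4RS,6Z,10Z,13R)-13-[2-(tert-butyldimethylsilyloxy)propan-2-yl]-6,10-dimethyloctadeca-6,10-diene-2,16-diyn-4-ol (both C4 epimers) | CC#CCC[C@@H](C(C)(C)O[Si](C)(C)C(C)(C)C)C/C=C(/C)CC/C=C(/C)CC(O)C#CC
F15 | step 9 | (6Z,10Z,13R)-13-[2-(tert-butyldimethylsilyloxy)propan-2-yl]-6,10-dimethyloctadeca-6,10-diene-2,16-diyn-4-one | CC#CCC[C@@H](C(C)(C)O[Si](C)(C)C(C)(C)C)C/C=C(/C)CC/C=C(/C)CC(=O)C#CC
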